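The numbers in the tables stem from a simulated flask with constants of no real substance; noise was put on by code.

Time is what this flask is asked about: it is read at 15 min, just past the last readings of three earlier runs with the same phase ratio and the same reagent charge.

| flask | starting material | reagent in the second phase | protic impurity | remark | time | volume of the second phase over the first |
|---|---|---|---|---|---|---|
| Thursday's | 10 mM | 19 mM | 1 mM | run made earlier |  |  |
| Tuesday's | 15 mM | 19 mM | 1 mM | run made earlier |  |  |
| Friday's | 20 mM | 19 mM | 2 mM | run made earlier |  |  |
| flask | 20 mM | 19.0 mM | 1.00 mM |  | 15 min | 2.0 |

| Thursday's: time / min | Thursday's: target / % | Tuesday's: time / min | Tuesday's: target / % | Friday's: time / min | Friday's: target / % |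
|---|---|---|---|---|---|
| 1.00 | 1.4 | 1.00 | 1.5 | 1.00 | 1.1 |
| 3.00 | 4.0 | 2.00 | 2.9 | 2.00 | 2.5 |
| 6.00 | 7.6 | 3.00 | 4.0 | 3.00 | 4.1 |
| 8.00 | 8.8 | 6.00 | 7.3 | 6.00 | 6.8 |
| 12.0 | 11.1 | 12.0 | 11.1 | 12.0 | 10.6 |

(each reading ± 0.3 percentage points)

- ochre: doubling the amount of reagent in the second phase, all else as stated
- blue: doubling the transfer coefficient of the reagent in the second phase, all else as stated

- in the second phase: reagent in the second phase; everything else is in the first
- charges count per volume of the first phase; a concentration in a rate is the amount of a species over the volume of its own phase; every rate counts per litre of the first phase
- steps that have been proposed: reagent in the reaction phase <-> reagent in the second phase; starting material + reagent in the reaction phase -> target; reagent in the reaction phase + target -> over-reacted product; starting material <-> dormant form; starting material + protic impurity -> quenched substrate; reagent in the reaction phase -> decomposed reagent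
- the earlier runs hold the two phases in the same ratio of volumes as the flask asked about

- amount of target at 15 min, in percent of the starting material charged
- the change that raises the amount of target at 15 min, in percent of the starting material charged most ("none" if none brings more than 2 percentage points) (ochre / blue / none)
- amount of target at 15 min, in percent of the starting material charged, after blue

We take the run in slow motion. In the first instants, Tuesday's target stands at 1.5% after 1.00 min and 2.9% after 2.00 min, a straight start in which we see no lag from the crossing of reagent into the reaction phase. Meanwhile the impurity can take at most 5.00% of this flask's starting material. The last readings of Thursday's and Tuesday's runs agree at 11.1% although their charges of starting material differ, so the formation of target looks pseudo-first-order in starting material.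

In the middle, the three runs gain on average 7.23% up to 6.00 min. We name the mean rise of target from 6.00 min to 12.0 min the late gain 3.7 percentage points. It is half of the early gain, though target stands at just 10.9% after 12.0 min, less than half of the charge. So the slowing looks like more than the starting material turned into target can account for, and these readings do not say what lies behind it.

For the end, we assume the pace holds. The remaining minutes add 1.8 points, so our figure is 12.8%. With no lag to read in Tuesday's start, we expect blue to stay near that figure. No run varied the reagent, but the proposed target step takes reagent in the reaction phase as a partner, so we choose ochre.

The forecast says 12.3%, below ours, chooses ochre and gives 13.5% after blue: “Faster transfer mainly speeds the approach to the same plateau”.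

The flask gives 13.1%. Ochre adds 7.4 points and blue 0.19 points, which leaves 13.3% after blue.

    reagent in the reaction phase ⇌ reagent in the second phase, rate k1*([reagent in the reaction phase] - [reagent in the second phase]/K1) per volume of the first phase (partition coefficient = 3.70, kL = 0.0750 s⁻¹)
    starting material + reagent in the reaction phase → target (k = 0.150 L mol⁻¹ s⁻¹)
    reagent in the reaction phase + target → over-reacted product (k = 0.150 L mol⁻¹ s⁻¹)
    starting material ⇌ dormant form (K = 0.780, k = 0.00200 s⁻¹)
    starting material + protic impurity → quenched substrate (k = 3.40 L mol⁻¹ s⁻¹)
    reagent in the reaction phase → decomposed reagent (k = 1.50 × 10⁻⁴ s⁻¹)

Starting material and dormant form relax with a half-life of 2.53 min, shorter than the 5.89 min by which half of this flask's target turnover is done. Between 7.50 min and 15.0 min, this flask's target rises at 3.7 points per 6.00 min, against the late gain of 3.7 points read in the earlier runs over an earlier window. In the neighbouring flask read at 1.0 h, target gains on average 1.4 points per 6.00 min after 15 min, and over-reacted product stands at 12.5% at that reading.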